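In this closed, stirred vessel, followed so far as the dusk run, I want the chain length and the conversion at 20 h.

common to all: initiator 0.21 mM
- dusk: free monomer 0.10 M; protic impurity 0.010 M; the very flask that is asked about, followed so far
- dawn: free monomer 0.20 M; protic impurity 0.010 M; run made earlier
- flask: free monomer 0.10 M; protic impurity 0.0100 M; time 20 h

| run | time / h | monomer in chains / % | free monomer / % |
|---|---|---|---|
| dusk | 0.667 | 0 | 87.9 |
| dusk | 1.33 | 0.4 | 86.3 |
| dusk | 2.50 | 0.7 | 82.7 |
| dusk | 4.00 | 2.0 | 77.6 |
| dusk | 8.00 | 6.0 | 64.8 |
| dawn | 1.33 | 0.9 | 90.8 |
| dawn | 4.00 | 4.4 | 80.6 |
| dawn | 6.00 | 6.5 | 72.7 |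
| dawn | 10.0 | 12.1 | 59.6 |
| dawn | 15.0 | 18.5 | 45.5 |

(each reading ± 0.5 percentage points)

* average number of monomer units in a chain (chains begun, living or dead) at 20 h
* part of the free monomer that has reacted at 20 h

- the average divides the monomer in chains by the number of chains begun, living and dead together
- the earlier runs do not show the number of chains; that part of a forecast is a guess

My zero of the scale is the statistical case of one chain per initiator. So I take Y = 476, the free monomer charged per initiator charged, the target degree of polymerisation. With u the fraction of the monomer charge in chains and b the fraction of the initiator charge that has begun a chain: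

dp = Y · u / b

Yet dusk at 8.00 h has lost 35.2% of its free monomer while its chains hold 6.0%. If the protic impurity takes its equal, 10.0% of the charge, then 19.2% still lies outside chains. Y counts the whole charge, so it is u that restricts dp to the monomer in chains.

Dusk's chains gained 4 percentage points over its last interval. Carried on in a straight line, that gives u = 18.0% at 20 h, so with the whole initiator charge begun I reckon dp = 85.7.

The forecast says dp 70 and c 64%. It stands below my dp, on the ground that "This is a guess, so I shade it to about 70 with a wide range".

The flask gives dp 80.8 and c 63.2%.

    free monomer + initiator → living end + monomer in chains (k = 5.50 × 10⁻⁴ /M/s)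
    free monomer + living end → monomer in chains + living end, rate k2*[living end]*[free monomer] (k = 0.0320 /M/s)
    monomer in chains + living end → free monomer + living end, rate k3*[living end] as long as [monomer in chains] is above zero (k = 3.00 × 10⁻⁴ /s)
    free monomer → uncatalysed product (k = 8.60 × 10⁻⁶ /s)
    protic impurity + free monomer → quenched substrate (k = 0.0230 /M/s)

At 20.0 h this flask holds 15.5% of its monomer charge in chains and keeps 8.97% of its initiator, so b is 91.0% and Y · u / b gives 81.1. The neighbour charged with 0.40 M of free monomer has Y = 1900, u = 25.5% and 0.0062% of its initiator left, so Y · u gives 486. That neighbour's dp is 486.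

(The data are simulated from invented constants; the scatter is artificial.)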